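Each ring holds the motif C5(OH)(CH3)–C6(H)–C7=C8, a homoallylic tertiary alcohol, which is the retron of the Pd-catalysed formate hydrogenolysis of a 5,6-epoxy-7-ene. Hydride enters C6 of the π-allyl, the C5–O bond stays as the alcohol, and the 7E olefin results. A 7E epoxide reacts with inversion at C6 (cis ring, 5'R,6'S); a 7Z epoxide, after π–σ–π isomerisation, with net retention (trans ring, 5S,6S). The two C5-epimeric rings that share 6S therefore come from the two enantiomeric Sharpless epoxides of one achiral allylic alcohol, one carried on as the 7E and the other as the 7Z olefin. The key-step precursor is the (5S,6R,7Z)-epoxy enoate 13; step 8 is its 7E twin.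

Key step: step 12

Remark: locants C1–C15 follow carotenoid numbering (C1 gem-dimethyl, C3 carbonyl, C5 carbinol, C6 methine, chain from C7). The SMILES is read as the all-E compound with one trans ring (5-OH anti to the chain, 5S,6S) and one cis ring (5'R,6'S). The CIP descriptor of C6 changes with the C7 substituent although the spatial arrangement does not.

Step 1
Reactants: 1 (±)-2,2,6-trimethylcyclohexane-1,4-dione
Product: 2 (±)-7,7,9-trimethyl-1,4-dioxaspiro[4.5]decan-8-one
Conditions: ethylene glycol (1.1 equiv), p-TsOH·H2O (cat.), toluene, reflux, Dean–Stark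
Reagents that add atoms: ethylene glycol, OCCO
Why: Acid-catalysed ketalisation with water removal should occur only at the unhindered C4 carbonyl (C3 of the future ring), because the other carbonyl is flanked by the gem-dimethyl and the methyl-bearing carbon; the racemic methine is erased in step 2.

Step 2
Reactants: 2 (±)-7,7,9-trimethyl-1,4-dioxaspiro[4.5]decan-8-one
Product: 4 7,9,9-trimethyl-1,4-dioxaspiro[4.5]dec-7-en-8-yl trifluoromethanesulfonate, via lithium enolate 3 (not isolated)
Conditions: LDA (1.1 equiv), THF, −78 → 0 °C; then PhNTf2, 0 °C → rt; aq. NH4Cl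
Reagents that add atoms: N-phenylbis(trifluoromethanesulfonimide), O=S(=O)(N(c1ccccc1)S(=O)(=O)C(F)(F)F)C(F)(F)F
Why: The ketone has a single α-hydrogen, so LDA can only give the tetrasubstituted enolate 3, which PhNTf2 triflates on oxygen (enol triflate formation).

Step 3
Reactants: 4 7,9,9-trimethyl-1,4-dioxaspiro[4.5]dec-7-en-8-yl trifluoromethanesulfonate
Product: 5 methyl 7,9,9-trimethyl-1,4-dioxaspiro[4.5]dec-7-ene-8-carboxylate
Conditions: Pd(OAc)2 (5 mol%), dppp (5 mol%), CO (1 atm), MeOH, Et3N (2 equiv), DMF, 70 °C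
Reagents that add atoms: carbon monoxide, [C-]#[O+]; methanol, CO
Why: Pd-catalysed methoxycarbonylation of an enol triflate (oxidative addition, CO insertion, methanolysis) tolerates tetrasubstituted cyclohexenyl triflates and brings in C7 at the ester level.

Step 4
Reactants: 5 methyl 7,9,9-trimethyl-1,4-dioxaspiro[4.5]dec-7-ene-8-carboxylate
Product: 6 (7,9,9-trimethyl-1,4-dioxaspiro[4.5]dec-7-en-8-yl)methanol
Conditions: DIBAL-H (2.5 equiv), CH2Cl2, −78 → 0 °C; aq. Rochelle salt
Reagents that add atoms: none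
Why: DIBAL-H reduces the conjugated ester by two 1,2-hydride additions to the primary allylic alcohol and leaves the ketal untouched.

Step 5
Reactants: 6 (7,9,9-trimethyl-1,4-dioxaspiro[4.5]dec-7-en-8-yl)methanol
Product: 7 (5R,6R)-5,6-epoxy alcohol (3-ethylene ketal)
Conditions: Ti(OiPr)4 (20 mol%), D-(−)-diethyl tartrate (28 mol%), t-BuOOH (2 equiv, in decane), 4 Å MS, CH2Cl2, −20 °C
Reagents that add atoms: tert-butyl hydroperoxide, CC(C)(C)OO
Why: Sharpless asymmetric epoxidation: the titanium–D-(−)-tartrate complex delivers the peroxide oxygen to one face of the tetrasubstituted allylic alcohol, so that C5 and C6 are set together as (5R,6R) by syn oxygen transfer (the facial rule by which L-(+)-tartrate gives 2S,3S-epoxides from E-allylic alcohols, transposed to this substrate).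

Step 6
Reactants: 7 (5R,6R)-5,6-epoxy alcohol
Product: 8 (5R,6S)-5,6-epoxy aldehyde
Conditions: TPAP (5 mol%), NMO (1.5 equiv), 4 Å MS, CH2Cl2, rt
Reagents that add atoms: none
Why: Ley–Griffith oxidation is neutral, stops at the aldehyde (which has no α-hydrogen) and leaves epoxide and ketal alone.

Step 7
Reactants: 8 (5R,6S)-5,6-epoxy aldehyde
Product: 9 (5R,6S,7E)-5,6-epoxy enone
Conditions: Ph3P=CHC(O)CH3 (2 equiv), toluene, 90 °C
Reagents that add atoms: 1-(triphenylphosphoranylidene)propan-2-one, CC(=O)C=P(c1ccccc1)(c1ccccc1)c1ccccc1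
Why: Wittig olefination with the stabilised acyl ylide runs without base or salt and should give the E-enone, the epoxide being inert to the ylide.

Step 8
Reactants: 9 (5R,6S,7E)-5,6-epoxy enone
Product: 10 cis-ring hydroxy enone (5R,6S,7E)
Conditions: Pd2(dba)3·CHCl3 (2.5 mol%), n-Bu3P (5 mol%), HCO2H (3 equiv), Et3N (3 equiv), 1,4-dioxane, rt
Reagents that add atoms: none
Why: Pd-catalysed formate hydrogenolysis of an alkenyl oxirane (Tsuji–Trost-type allylic reduction): Pd(0) opens the epoxide anti to the C6–O bond, the syn-acyl π-allyl keeps its face and the hydride passes from Pd to C6, so C6 is inverted, its hydrogen lies anti to the C5 hydroxyl (cis ring, 5R,6S) and the 7E olefin stays conjugated.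

Step 9
Reactants: 6 (7,9,9-trimethyl-1,4-dioxaspiro[4.5]dec-7-en-8-yl)methanol
Product: 11 (5S,6S)-5,6-epoxy alcohol (3-ethylene ketal)
Conditions: Ti(OiPr)4 (20 mol%), L-(+)-diethyl tartrate (28 mol%), t-BuOOH (2 equiv, in decane), 4 Å MS, CH2Cl2, −20 °C
Reagents that add atoms: tert-butyl hydroperoxide, CC(C)(C)OO
Why: Sharpless asymmetric epoxidation as in step 5 with the enantiomeric L-(+)-tartrate, which should give the mirror-image (5S,6S)-epoxide.

Step 10
Reactants: 11 (5S,6S)-5,6-epoxy alcohol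
Product: 12 (5S,6R)-5,6-epoxy aldehyde
Conditions: TPAP (5 mol%), NMO (1.5 equiv), 4 Å MS, CH2Cl2, rt
Reagents that add atoms: none
Why: Ley–Griffith oxidation as in step 6; the quaternary α-carbon cannot epimerise.

Step 11
Reactants: 12 (5S,6R)-5,6-epoxy aldehyde
Product: 13 (5S,6R,7Z)-5,6-epoxy enoate (methyl ester)
Conditions: (CF3CH2O)2P(O)CH2CO2Me (1.2 equiv), KHMDS (1.15 equiv), 18-crown-6 (3 equiv), THF, −78 °C
Reagents that add atoms: methyl bis(2,2,2-trifluoroethyl)phosphonoacetate, COC(=O)CP(=O)(OCC(F)(F)F)OCC(F)(F)F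
Why: Still–Gennari olefination: the bis(trifluoroethyl) phosphonate with a dissociated potassium counter-ion eliminates fast from the kinetically formed adduct and should give the Z-enoate.

Step 12
Reactants: 13 (5S,6R,7Z)-5,6-epoxy enoate
Product: 14 trans-ring hydroxy enoate (5S,6S,7E)
Conditions: Pd2(dba)3·CHCl3 (2.5 mol%), n-Bu3P (5 mol%, one phosphine per Pd), HCO2H (3 equiv), Et3N (3 equiv), 1,4-dioxane, rt
Reagents that add atoms: none
Why: Pd(0) ionises the vinyl epoxide with inversion at C6 to a zwitterionic π-allyl/alkoxide in which the ester on C8 is anti because of the Z olefin; A(1,3) strain against the fully substituted C6 terminus drives η3–η1–η3 isomerisation through the C8-bound (α-ester) σ-complex, which places the ester syn and moves Pd to the C6 face that the oxygen has just left. Formate then binds Pd, loses CO2, and the hydride passes from Pd to C6, the more substituted allyl terminus, so that the C6–H bond is syn to the C5–OH (net retention): this is the trans ring (5S,6S) with the 7E enoate. The closest known reaction type is the Pd/formate hydrogenolysis of alkenyl oxiranes (Tsuji–Trost-type allylic reduction), known for γ,δ-epoxy enoates to give inversion from E and net retention from Z olefins; no ring is closed. C6 is the only new stereocenter and is controlled by chirality transfer from the Sharpless-derived epoxide together with the olefin geometry, while C5 is carried over untouched as the tertiary alcohol. The step needs hydride delivery at C6 and not at C8, and isomerisation before hydride transfer: the first is secured by the ester, which holds Pd at C8 and keeps the product conjugated, and by the quaternary C1 and C5, which offer no β-hydrogen for diene formation; the second by the strain of the anti complex and by the use of only one phosphine per palladium.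

Step 13
Reactants: 14 trans-ring hydroxy enoate (5S,6S,7E)
Product: 16 trans-ring hydroxy enone (5S,6S,7E), via Weinreb amide 15 (not isolated)
Conditions: MeNH(OMe)·HCl (1.5 equiv), i-PrMgCl (4 equiv), THF, −20 °C; then MeMgBr (3 equiv), −20 → 0 °C; aq. NH4Cl
Reagents that add atoms: methylmagnesium bromide, C[Mg]Br
Why: Weinreb ketone synthesis in one pot: the chloromagnesium amide converts the ester into amide 15, whose chelated tetrahedral adduct with MeMgBr collapses to the methyl ketone only on work-up, so no tertiary alcohol forms and the C5 alkoxide is a spectator.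

Step 14
Reactants: 10 cis-ring hydroxy enone (5R,6S,7E)
Product: 17 cis-ring C15 vinyl carbinol (5R,6S,7E; C9 epimers)
Conditions: CH2=CHMgBr (3 equiv), THF, −78 → 0 °C; aq. NH4Cl
Reagents that add atoms: vinylmagnesium bromide, C=C[Mg]Br
Why: Vinyl Grignard reagents add 1,2 to ionone-type enones; the first equivalent is consumed by the C5 hydroxyl and the two C9 epimers converge in step 15.

Step 15
Reactants: 17 cis-ring C15 vinyl carbinol
Product: 18 cis-ring C15 triphenylphosphonium bromide (5R,6S,7E,9E)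
Conditions: Ph3P·HBr (1.05 equiv), CH2Cl2, 0 °C → rt
Reagents that add atoms: triphenylphosphine hydrobromide, [Br-].c1ccccc1[PH+](c1ccccc1)c1ccccc1
Why: Ph3P·HBr ionises the doubly allylic tertiary carbinol to a pentadienyl cation that triphenylphosphine captures at the unhindered C11 terminus (SN1' allylic transposition), which should give the conjugated 7E,9E salt while the saturated C5 carbinol stays.

Step 16
Reactants: 16 trans-ring hydroxy enone (5S,6S,7E)
Product: 19 trans-ring C15 vinyl carbinol (5S,6S,7E; C9 epimers)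
Conditions: CH2=CHMgBr (3 equiv), THF, −78 → 0 °C; aq. NH4Cl
Reagents that add atoms: vinylmagnesium bromide, C=C[Mg]Br
Why: Grignard 1,2-addition as in step 14; the hindered tertiary C6–H is not deprotonated, so C6 is kept.

Step 17
Reactants: 19 trans-ring C15 vinyl carbinol
Product: 20 trans-ring C15 triphenylphosphonium bromide (5S,6S,7E,9E)
Conditions: Ph3P·HBr (1.05 equiv), CH2Cl2, 0 °C → rt
Reagents that add atoms: triphenylphosphine hydrobromide, [Br-].c1ccccc1[PH+](c1ccccc1)c1ccccc1
Why: SN1' allylic transposition with phosphine capture as in step 15.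

Step 18
Reactants: 18 cis-ring C15 triphenylphosphonium bromide; 21 (2E,4E,6E)-2,7-dimethylocta-2,4,6-trienedial (3 equiv)
Product: 23 cis-ring C25 apo-aldehyde (all-E), via phosphonium ylide 22 (not isolated)
Conditions: NaOMe (1.1 equiv), MeOH/CH2Cl2, 0 °C → rt; then n-heptane, 80 °C, dark
Reagents that add atoms: none
Why: Wittig reaction of ylide 22 with an excess of the symmetrical dialdehyde should stop after one olefination; the new 11,12 double bond forms as an E/Z mixture from which the hindered Z isomer reverts to E on heating.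

Step 19
Reactants: 20 trans-ring C15 triphenylphosphonium bromide; 23 cis-ring C25 apo-aldehyde
Product: 25 C40 bis(ethylene ketal) (all-E; 5S,6S,5'R,6'S), via phosphonium ylide 24 (not isolated)
Conditions: NaOMe (1.2 equiv), MeOH/CH2Cl2, 0 °C → rt; then n-heptane, reflux, dark, N2
Reagents that add atoms: none
Why: The second Wittig reaction, now with the trans-ring ylide 24, completes the C40 chain; thermal equilibration should give the all-E polyene, and neither C5 nor C6 is touched.

Step 20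
Reactants: 25 C40 bis(ethylene ketal)
Product: 26 (all-E,5S,6S,5'R,6'S)-5,5'-dihydroxy-5,6,5',6'-tetrahydro-β,β-carotene-3,3'-dione (CNP0366900.1)
Conditions: 1 M aq. HCl, THF, 0 °C → rt, dark, N2
Reagents that add atoms: water, O
Why: Dilute aqueous acid hydrolyses both dioxolanes to the C3 ketones (ketal hydrolysis); C6 is not α to the new carbonyl and C5 is not ionised under these conditions, so the four stereocenters should be retained.

Compound list
1 | (±)-2,2,6-trimethylcyclohexane-1,4-dione | CC1CC(=O)CC(C)(C)C1=O | starting material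
2 | (±)-7,7,9-trimethyl-1,4-dioxaspiro[4.5]decan-8-one | CC1CC2(CC(C)(C)C1=O)OCCO2 | intermediate
3 | lithium 7,9,9-trimethyl-1,4-dioxaspiro[4.5]dec-7-en-8-olate | [Li+].CC1=C([O-])C(C)(C)CC2(C1)OCCO2 | intermediate (not isolated)
4 | 7,9,9-trimethyl-1,4-dioxaspiro[4.5]dec-7-en-8-yl trifluoromethanesulfonate | CC1=C(OS(=O)(=O)C(F)(F)F)C(C)(C)CC2(C1)OCCO2 | intermediate
5 | methyl 7,9,9-trimethyl-1,4-dioxaspiro[4.5]dec-7-ene-8-carboxylate | COC(=O)C1=C(C)CC2(CC1(C)C)OCCO2 | intermediate
6 | (7,9,9-trimethyl-1,4-dioxaspiro[4.5]dec-7-en-8-yl)methanol | OCC1=C(C)CC2(CC1(C)C)OCCO2 | intermediate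
7 | [(1'R,6'R)-2',2',6'-trimethylspiro[1,3-dioxolane-2,4'-[7]oxabicyclo[4.1.0]heptan]-1'-yl]methanol (5R,6R) | OC[C@]12C(C)(C)CC3(OCCO3)C[C@@]1(C)O2 | intermediate
8 | (1'S,6'R)-2',2',6'-trimethylspiro[1,3-dioxolane-2,4'-[7]oxabicyclo[4.1.0]heptane]-1'-carbaldehyde (5R,6S) | O=C[C@]12C(C)(C)CC3(OCCO3)C[C@@]1(C)O2 | intermediate
9 | (E)-4-[(1'S,6'R)-2',2',6'-trimethylspiro[1,3-dioxolane-2,4'-[7]oxabicyclo[4.1.0]heptan]-1'-yl]but-3-en-2-one (5R,6S,7E) | CC(=O)/C=C/[C@]12C(C)(C)CC3(OCCO3)C[C@@]1(C)O2 | intermediate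
10 | (E)-4-[(7R,8S)-7-hydroxy-7,9,9-trimethyl-1,4-dioxaspiro[4.5]decan-8-yl]but-3-en-2-one (cis ring, 5R,6S) | CC(=O)/C=C/[C@H]1C(C)(C)CC2(OCCO2)C[C@@]1(C)O | intermediate
11 | [(1'S,6'S)-2',2',6'-trimethylspiro[1,3-dioxolane-2,4'-[7]oxabicyclo[4.1.0]heptan]-1'-yl]methanol (5S,6S) | OC[C@@]12C(C)(C)CC3(OCCO3)C[C@]1(C)O2 | intermediate
12 | (1'R,6'S)-2',2',6'-trimethylspiro[1,3-dioxolane-2,4'-[7]oxabicyclo[4.1.0]heptane]-1'-carbaldehyde (5S,6R) | O=C[C@@]12C(C)(C)CC3(OCCO3)C[C@]1(C)O2 | intermediate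
13 | methyl (Z)-3-[(1'R,6'S)-2',2',6'-trimethylspiro[1,3-dioxolane-2,4'-[7]oxabicyclo[4.1.0]heptan]-1'-yl]prop-2-enoate (5S,6R,7Z) | COC(=O)/C=C\[C@@]12C(C)(C)CC3(OCCO3)C[C@]1(C)O2 | intermediate
14 | methyl (E)-3-[(7S,8S)-7-hydroxy-7,9,9-trimethyl-1,4-dioxaspiro[4.5]decan-8-yl]prop-2-enoate (trans ring, 5S,6S) | COC(=O)/C=C/[C@H]1C(C)(C)CC2(OCCO2)C[C@]1(C)O | intermediate
15 | (E)-3-[(7S,8S)-7-hydroxy-7,9,9-trimethyl-1,4-dioxaspiro[4.5]decan-8-yl]-N-methoxy-N-methylprop-2-enamide | CON(C)C(=O)/C=C/[C@H]1C(C)(C)CC2(OCCO2)C[C@]1(C)O | intermediate (not isolated)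
16 | (E)-4-[(7S,8S)-7-hydroxy-7,9,9-trimethyl-1,4-dioxaspiro[4.5]decan-8-yl]but-3-en-2-one (trans ring, 5S,6S) | CC(=O)/C=C/[C@H]1C(C)(C)CC2(OCCO2)C[C@]1(C)O | intermediate
17 | (1E)-1-[(7R,8S)-7-hydroxy-7,9,9-trimethyl-1,4-dioxaspiro[4.5]decan-8-yl]-3-methylpenta-1,4-dien-3-ol (both C3 epimers) | C=CC(C)(O)/C=C/[C@H]1C(C)(C)CC2(OCCO2)C[C@@]1(C)O | intermediate
18 | [(2E,4E)-5-[(7R,8S)-7-hydroxy-7,9,9-trimethyl-1,4-dioxaspiro[4.5]decan-8-yl]-3-methylpenta-2,4-dien-1-yl]triphenylphosphonium bromide | [Br-].c1ccccc1[P+](c1ccccc1)(c1ccccc1)C/C=C(C)/C=C/[C@H]1C(C)(C)CC2(OCCO2)C[C@@]1(C)O | intermediate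
19 | (1E)-1-[(7S,8S)-7-hydroxy-7,9,9-trimethyl-1,4-dioxaspiro[4.5]decan-8-yl]-3-methylpenta-1,4-dien-3-ol (both C3 epimers) | C=CC(C)(O)/C=C/[C@H]1C(C)(C)CC2(OCCO2)C[C@]1(C)O | intermediate
20 | [(2E,4E)-5-[(7S,8S)-7-hydroxy-7,9,9-trimethyl-1,4-dioxaspiro[4.5]decan-8-yl]-3-methylpenta-2,4-dien-1-yl]triphenylphosphonium bromide | [Br-].c1ccccc1[P+](c1ccccc1)(c1ccccc1)C/C=C(C)/C=C/[C@H]1C(C)(C)CC2(OCCO2)C[C@]1(C)O | intermediate
21 | (2E,4E,6E)-2,7-dimethylocta-2,4,6-trienedial | O=C/C(C)=C/C=C/C=C(C)/C=O | starting material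
22 | ylide of 18: (2E,4E)-5-[(7R,8S)-7-hydroxy-7,9,9-trimethyl-1,4-dioxaspiro[4.5]decan-8-yl]-3-methylpenta-2,4-dienylidene(triphenyl)phosphorane | c1ccccc1[P+](c1ccccc1)(c1ccccc1)[CH-]/C=C(C)/C=C/[C@H]1C(C)(C)CC2(OCCO2)C[C@@]1(C)O | intermediate (not isolated)
23 | (2E,4E,6E,8E,10E,12E)-13-[(7R,8S)-7-hydroxy-7,9,9-trimethyl-1,4-dioxaspiro[4.5]decan-8-yl]-2,7,11-trimethyltrideca-2,4,6,8,10,12-hexaenal | O=C/C(C)=C/C=C/C=C(C)/C=C/C=C(C)/C=C/[C@H]1C(C)(C)CC2(OCCO2)C[C@@]1(C)O | intermediate
24 | ylide of 20: (2E,4E)-5-[(7S,8S)-7-hydroxy-7,9,9-trimethyl-1,4-dioxaspiro[4.5]decan-8-yl]-3-methylpenta-2,4-dienylidene(triphenyl)phosphorane | c1ccccc1[P+](c1ccccc1)(c1ccccc1)[CH-]/C=C(C)/C=C/[C@H]1C(C)(C)CC2(OCCO2)C[C@]1(C)O | intermediate (not isolated)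
25 | 3,3'-bis(ethylene ketal) of 26: (all-E,5S,6S,5'R,6'S)-3,3:3',3'-bis(ethylenedioxy)-5,6,5',6'-tetrahydro-β,β-carotene-5,5'-diol | CC(/C=C/C=C(C)/C=C/[C@H]1C(C)(C)CC2(OCCO2)C[C@]1(C)O)=C\C=C\C=C(C)\C=C\C=C(C)\C=C\[C@H]1C(C)(C)CC2(OCCO2)C[C@@]1(C)O | intermediate
26 | (all-E,5S,6S,5'R,6'S)-5,5'-dihydroxy-5,6,5',6'-tetrahydro-β,β-carotene-3,3'-dione | CC(/C=C/C=C(C)/C=C/[C@H]1C(C)(C)CC(=O)C[C@]1(C)O)=C\C=C\C=C(C)\C=C\C=C(C)\C=C\[C@H]1C(C)(C)CC(=O)C[C@@]1(C)O | target

Total step count: 20
Longest linear sequence: 13 steps (1–4, 9–13, 16, 17, 19, 20)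

Steps most likely to fail

1. Step 12 (key step). Hydride transfer may outrun the syn/anti isomerisation, or the ester-stabilised allyl may lose its facial integrity; material would then leak into the cis ring or into the 7Z olefin, which can lactonise with the C5 alkoxide. Hydride delivery at C8 would also deconjugate the ester. The fallback sets out from 12 and comes back at 14; it fixes C6 by hydroxyl-directed hydrogenation instead of by the π-allyl. Wittig reaction of 12 with methyl (triphenylphosphoranylidene)acetate should give methyl (E)-3-[(1'R,6'S)-2',2',6'-trimethylspiro[1,3-dioxolane-2,4'-[7]oxabicyclo[4.1.0]heptan]-1'-yl]prop-2-enoate F1. SmI2 (THF/MeOH, −78 °C) should open the epoxide by electron transfer through the enoate to the β,γ-unsaturated hydroxy ester with an exocyclic C6=C7 bond, methyl 3-[(7S)-7-hydroxy-7,9,9-trimethyl-1,4-dioxaspiro[4.5]decan-8-ylidene]propanoate F2. Crabtree's catalyst under H2 (CH2Cl2) should deliver hydrogen to C6 from the face of the C5 hydroxyl and give methyl 3-[(7S,8S)-7-hydroxy-7,9,9-trimethyl-1,4-dioxaspiro[4.5]decan-8-yl]propanoate F3. α-Selenenylation (LDA, 2.2 equiv; PhSeBr) would give methyl 3-[(7S,8S)-7-hydroxy-7,9,9-trimethyl-1,4-dioxaspiro[4.5]decan-8-yl]-2-(phenylselanyl)propanoate F4, and oxidation (H2O2, pyridine, 0 °C) with syn elimination of the selenoxide would return the E-enoate 14.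

2. Step 9 (the same holds for step 5). The hindered tetrasubstituted allylic alcohol may epoxidise slowly, so that the titanium Lewis acid opens the epoxy alcohol and the enantiomeric purity erodes. The fallback sets out from 6 and comes back at 7 and 11; it replaces the two asymmetric epoxidations by one racemic epoxidation and an enzymatic resolution that uses both enantiomers. mCPBA/NaHCO3 (CH2Cl2, 0 °C) on 6 should give racemic 7/11. A lipase (Burkholderia cepacia lipase or CAL-B, vinyl acetate, MTBE), screened so that the (5S,6S)-alcohol is acylated, would give [(1'S,6'S)-2',2',6'-trimethylspiro[1,3-dioxolane-2,4'-[7]oxabicyclo[4.1.0]heptan]-1'-yl]methyl acetate F5 and leave 7. After separation, K2CO3/MeOH on F5 would return 11.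

3. Step 17. The acid that ionises the C9 carbinol may also cleave the dioxolane with the water set free, or let the C5 hydroxyl cyclise onto the pentadienyl cation. The fallback sets out from 16 and comes back at 20; it builds the C15 salt by two-carbon olefination and never forms a cation. Horner–Wadsworth–Emmons reaction of 16 with triethyl phosphonoacetate (NaH, THF) should give, after separation from the 9Z isomer, ethyl (2E,4E)-5-[(7S,8S)-7-hydroxy-7,9,9-trimethyl-1,4-dioxaspiro[4.5]decan-8-yl]-3-methylpenta-2,4-dienoate F6. DIBAL-H (CH2Cl2, −78 °C) would give (2E,4E)-5-[(7S,8S)-7-hydroxy-7,9,9-trimethyl-1,4-dioxaspiro[4.5]decan-8-yl]-3-methylpenta-2,4-dien-1-ol F7. Appel bromination (CBr4, PPh3, CH2Cl2, 0 °C), which spares the hindered tertiary alcohol, would give (7S,8S)-8-[(1E,3E)-5-bromo-3-methylpenta-1,3-dien-1-yl]-7,9,9-trimethyl-1,4-dioxaspiro[4.5]decan-7-ol F8, and triphenylphosphine (toluene, rt) would convert it into salt 20.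

Further compounds
F1 | step 12 | methyl (E)-3-[(1'R,6'S)-2',2',6'-trimethylspiro[1,3-dioxolane-2,4'-[7]oxabicyclo[4.1.0]heptan]-1'-yl]prop-2-enoate | COC(=O)/C=C/[C@@]12C(C)(C)CC3(OCCO3)C[C@]1(C)O2
F2 | step 12 | methyl 3-[(7S)-7-hydroxy-7,9,9-trimethyl-1,4-dioxaspiro[4.5]decan-8-ylidene]propanoate (C6=C7 geometry not fixed) | COC(=O)CC=C1C(C)(C)CC2(OCCO2)C[C@]1(C)O
F3 | step 12 | methyl 3-[(7S,8S)-7-hydroxy-7,9,9-trimethyl-1,4-dioxaspiro[4.5]decan-8-yl]propanoate | COC(=O)CC[C@H]1C(C)(C)CC2(OCCO2)C[C@]1(C)O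
F4 | step 12 | methyl 3-[(7S,8S)-7-hydroxy-7,9,9-trimethyl-1,4-dioxaspiro[4.5]decan-8-yl]-2-(phenylselanyl)propanoate (both C2 epimers) | COC(=O)C([Se]c1ccccc1)C[C@H]1C(C)(C)CC2(OCCO2)C[C@]1(C)O
F5 | step 9 | [(1'S,6'S)-2',2',6'-trimethylspiro[1,3-dioxolane-2,4'-[7]oxabicyclo[4.1.0]heptan]-1'-yl]methyl acetate | CC(=O)OC[C@@]12C(C)(C)CC3(OCCO3)C[C@]1(C)O2
F6 | step 17 | ethyl (2E,4E)-5-[(7S,8S)-7-hydroxy-7,9,9-trimethyl-1,4-dioxaspiro[4.5]decan-8-yl]-3-methylpenta-2,4-dienoate | CCOC(=O)/C=C(C)/C=C/[C@H]1C(C)(C)CC2(OCCO2)C[C@]1(C)O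
F7 | step 17 | (2E,4E)-5-[(7S,8S)-7-hydroxy-7,9,9-trimethyl-1,4-dioxaspiro[4.5]decan-8-yl]-3-methylpenta-2,4-dien-1-ol | OC/C=C(C)/C=C/[C@H]1C(C)(C)CC2(OCCO2)C[C@]1(C)O
F8 | step 17 | (7S,8S)-8-[(1E,3E)-5-bromo-3-methylpenta-1,3-dien-1-yl]-7,9,9-trimethyl-1,4-dioxaspiro[4.5]decan-7-ol | BrC/C=C(C)/C=C/[C@H]1C(C)(C)CC2(OCCO2)C[C@]1(C)O
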